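**Retrosynthesis**
- Torilin ⇒ the C8 angelate is installed last on the 8-hydroxy-11-acetoxy-guai-4-en-3-one. The 5/7 bicyclic enone comes from one intramolecular Pauson–Khand [2+2+1] cycloaddition of a 1,7-enyne. That step builds the cyclopentenone and the cycloheptane together and sets C1.
- The enyne's C9–C10 bond is formed by (E)-crotylboration of an α-silyloxy aldehyde. C9 is then deoxygenated, so C10 is set by stereorelay from C8.
- C7 and C8 come from (S)-3-hydroxy-γ-butyrolactone: trans-selective enolate propargylation, then MeMgBr opening to the C11 tertiary carbinol and the C9 primary alcohol.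
- No carbocycle exists until the Pauson–Khand step.

Assumptions: the angelate is the (Z)-2-methylbut-2-enoate, as in the given SMILES. Dr at C10 and C1 is taken as substrate-controlled, with any minor isomers separable by chromatography.

---

**Step 1**
Reactants: 1 (S)-3-hydroxy-γ-butyrolactone; 2 tert-butyldimethylsilyl chloride
Product: 3 (S)-4-(tert-butyldimethylsilyloxy)oxolan-2-one
Conditions: TBSCl, imidazole, DMF, 0→25 °C
Reagents that add atoms: TBSCl, CC(C)(C)[Si](C)(C)Cl
Why: Silyl protection of the secondary alcohol (C8 oxygen), which also prevents E1cB loss of the β-oxygen in the next step.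

**Step 2**
Reactants: 3; 4 1-bromo-2-butyne
Product: 5 (3S,4S)-3-(but-2-yn-1-yl)-4-(TBSO)oxolan-2-one
Conditions: LDA, THF, −78 °C; then 4, DMPU, −78→−40 °C
Reagents that add atoms: 1-bromo-2-butyne, CC#CCBr
Why: Lactone enolate alkylation occurs anti to the β-OTBS group, so C6 ends up trans to O8. This sets C7 with the relative configuration required by torilin (C11 anti to O8 in the zigzag C6–C9 chain).

**Step 3**
Reactants: 5; 6 methylmagnesium bromide
Product: 7 (2S,3S)-3-(but-2-yn-1-yl)-2-(TBSO)-4-methylpentane-1,4-diol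
Conditions: MeMgBr, CeCl3, THF, −78→0 °C
Reagents that add atoms: MeMgBr, C[Mg]Br
Why: Double Grignard addition to the lactone carbonyl (with the cerium additive suppressing enolisation and α-epimerisation) opens the ring and gives the C11 dimethyl carbinol and the free primary C9 alcohol, with no change at C7 or C8.

**Step 4**
Reactants: 7; 8 acetic anhydride
Product: 9 (3S,4S)-5-acetoxy-3-(but-2-yn-1-yl)-4-(TBSO)-2-methylpentan-2-yl acetate
Conditions: Ac2O, DMAP, Et3N, CH2Cl2, 40 °C
Reagents that add atoms: acetic anhydride, CC(=O)OC(C)=O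
Why: Acylation of both hydroxyls; the tertiary C11 acetate is the natural product's own group, so it is installed now and also blocks lactol formation later.

**Step 5**
Reactants: 9
Product: 10 (3S,4S)-3-(but-2-yn-1-yl)-4-(TBSO)-5-hydroxy-2-methylpentan-2-yl acetate
Conditions: K2CO3, MeOH, 0 °C
Reagents that add atoms: none
Why: Chemoselective methanolysis of the unhindered primary acetate; the tertiary acetate and the silyl ether survive.

**Step 6**
Reactants: 10
Product: 11 (3S,4S)-3-(but-2-yn-1-yl)-4-(TBSO)-2-methyl-5-oxopentan-2-yl acetate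
Conditions: Dess–Martin periodinane, NaHCO3, CH2Cl2, 0→25 °C
Reagents that add atoms: none
Why: Dess–Martin oxidation of the primary alcohol to the α-silyloxy aldehyde; the aldehyde is used crude to avoid α-epimerisation at C8.

**Step 7**
Reactants: 11; 12 (E)-crotylboronic acid pinacol ester
Product: 13 (3R,4R,5S,6S)-6-(but-2-yn-1-yl)-5-(TBSO)-4-hydroxy-3,7-dimethyloct-1-en-7-yl acetate
Conditions: 12, toluene, 25→40 °C, 48 h; then aq. NaOH workup
Reagents that add atoms: (E)-crotyl-Bpin, C/C=C/CB1OC(C)(C)C(C)(C)O1
Why: Crotylboration proceeds through a chair Zimmerman–Traxler transition state. The (E)-reagent gives the anti relationship between C9-OH and C10-Me, and Felkin–Anh attack anti to the C8–OTBS bond gives the anti relationship between C8-O and C9-OH. Together these make C10-Me syn to C8-O after C9 is removed, which is the required relation.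

**Step 8**
Reactants: 13; 14 phenyl chlorothionoformate
Product: 15 O-[(3R,4R,5S,6S)-…-4-yl] O-phenyl thionocarbonate of 13
Conditions: PhOC(S)Cl, DMAP, pyridine, CH2Cl2, 0→25 °C
Reagents that add atoms: phenyl chlorothionoformate, S=C(Cl)Oc1ccccc1
Why: Activation of the secondary C9 alcohol for radical deoxygenation (Robins variant of the Barton–McCombie reaction).

**Step 9**
Reactants: 15
Product: 16 (3S,5R,6S)-6-(but-2-yn-1-yl)-5-(TBSO)-3,7-dimethyloct-1-en-7-yl acetate
Conditions: Bu3SnH (0.3 M), AIBN, PhMe, 110 °C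
Reagents that add atoms: none
Why: Barton–McCombie deoxygenation removes the C9 stereocentre and leaves the C10 methyl-bearing vinyl centre fixed; the high tin-hydride concentration outcompetes 5-exo-dig cyclisation of the C9 radical onto the alkyne.

**Step 10**
Reactants: 16; 17 carbon monoxide
Product: 18 (1R,7S,8R,10S)-8-(TBSO)-3-oxoguai-4-en-11-yl acetate
Conditions: Co2(CO)8, CH2Cl2, 25 °C; then TMTU, CO (1 atm), PhMe, 70 °C
Reagents that add atoms: carbon monoxide, [C-]#[O+]
Why: Intramolecular Pauson–Khand reaction is a formal [2+2+1] cycloaddition of the methyl alkyne, the vinyl group and CO. It forms the C5–C1 and C3–C2 bonds, giving the cyclopentenone (C3=O, C4=C5) and the cycloheptane in one step. C1 is set with its new C1–C2 bond trans to the C10 methyl, which sits pseudo-equatorial in the seven-membered transition state.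

**Step 11**
Reactants: 18
Product: 19 (1R,7S,8R,10S)-8-hydroxy-3-oxoguai-4-en-11-yl acetate
Conditions: HF·pyridine, pyridine, THF, 25 °C, 24 h
Reagents that add atoms: none
Why: Buffered fluoride cleaves the secondary TBS ether; the tertiary acetate, enone and all stereocentres are untouched.

**Step 12**
Reactants: 19; 20 angelic acid
Product: 21 torilin, (1R,7S,8R,10S)-8-angeloyloxy-3-oxoguai-4-en-11-yl acetate
Conditions: 20, 2,4,6-trichlorobenzoyl chloride, Et3N, THF, 25 °C; then 19, DMAP, PhMe, 25 °C
Reagents that add atoms: angelic acid (supplies the angeloyl group), C/C=C(/C)C(=O)O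
Why: Yamaguchi esterification through the mixed anhydride acylates only the secondary C8 alcohol and retains the (Z) geometry at rt; the tertiary position is already acetylated.

---

**Compound list**

1 | (S)-3-hydroxy-γ-butyrolactone | O=C1C[C@H](O)CO1 | starting material
2 | tert-butyldimethylsilyl chloride | CC(C)(C)[Si](C)(C)Cl | starting material
3 | (S)-4-(TBSO)oxolan-2-one | O=C1C[C@H](O[Si](C)(C)C(C)(C)C)CO1 | intermediate
4 | 1-bromo-2-butyne | CC#CCBr | starting material
5 | (3S,4S)-3-(but-2-yn-1-yl)-4-(TBSO)oxolan-2-one | O=C1OC[C@@H](O[Si](C)(C)C(C)(C)C)[C@@H]1CC#CC | intermediate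
6 | methylmagnesium bromide | C[Mg]Br | starting material
7 | (2S,3S)-3-(but-2-yn-1-yl)-2-(TBSO)-4-methylpentane-1,4-diol | OC[C@@H](O[Si](C)(C)C(C)(C)C)[C@H](CC#CC)C(C)(C)O | intermediate
8 | acetic anhydride | CC(=O)OC(C)=O | starting material
9 | (3S,4S)-5-acetoxy-3-(but-2-yn-1-yl)-4-(TBSO)-2-methylpentan-2-yl acetate | CC(=O)OC[C@@H](O[Si](C)(C)C(C)(C)C)[C@H](CC#CC)C(C)(C)OC(C)=O | intermediate
10 | (3S,4S)-3-(but-2-yn-1-yl)-4-(TBSO)-5-hydroxy-2-methylpentan-2-yl acetate | OC[C@@H](O[Si](C)(C)C(C)(C)C)[C@H](CC#CC)C(C)(C)OC(C)=O | intermediate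
11 | (3S,4S)-3-(but-2-yn-1-yl)-4-(TBSO)-2-methyl-5-oxopentan-2-yl acetate | O=C[C@@H](O[Si](C)(C)C(C)(C)C)[C@H](CC#CC)C(C)(C)OC(C)=O | intermediate
12 | (E)-crotylboronic acid pinacol ester | C/C=C/CB1OC(C)(C)C(C)(C)O1 | starting material
13 | (3R,4R,5S,6S)-6-(but-2-yn-1-yl)-5-(TBSO)-4-hydroxy-3,7-dimethyloct-1-en-7-yl acetate | C=C[C@@H](C)[C@@H](O)[C@@H](O[Si](C)(C)C(C)(C)C)[C@H](CC#CC)C(C)(C)OC(C)=O | intermediate
14 | phenyl chlorothionoformate | S=C(Cl)Oc1ccccc1 | starting material
15 | O-phenyl thionocarbonate of 13 | C=C[C@@H](C)[C@@H](OC(=S)Oc1ccccc1)[C@@H](O[Si](C)(C)C(C)(C)C)[C@H](CC#CC)C(C)(C)OC(C)=O | intermediate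
16 | (3S,5R,6S)-6-(but-2-yn-1-yl)-5-(TBSO)-3,7-dimethyloct-1-en-7-yl acetate (1,7-enyne) | C=C[C@@H](C)C[C@@H](O[Si](C)(C)C(C)(C)C)[C@H](CC#CC)C(C)(C)OC(C)=O | intermediate
17 | carbon monoxide | [C-]#[O+] | starting material
18 | (1R,7S,8R,10S)-8-(TBSO)-3-oxoguai-4-en-11-yl acetate | CC(C)(C)[Si](C)(C)O[C@@H]1C[C@H](C)[C@H]2CC(=O)C(C)=C2C[C@@H]1C(C)(C)OC(C)=O | intermediate
19 | (1R,7S,8R,10S)-8-hydroxy-3-oxoguai-4-en-11-yl acetate | O[C@@H]1C[C@H](C)[C@H]2CC(=O)C(C)=C2C[C@@H]1C(C)(C)OC(C)=O | intermediate
20 | angelic acid ((Z)-2-methylbut-2-enoic acid) | C/C=C(/C)C(=O)O | starting material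
21 | torilin | C/C=C(/C)C(=O)O[C@@H]1C[C@H](C)[C@H]2CC(=O)C(C)=C2C[C@@H]1C(C)(C)OC(C)=O | target

---

**Total step count:** 12
**Longest linear sequence:** 12 steps, from 1 to 21

**Three steps most likely to fail**
1. Step 10 (Pauson–Khand): closing a seven-membered ring from a 1,7-enyne can be slow, and the C1 diastereoselectivity may be modest. Fallback: Buchwald-type titanocene-mediated enyne cyclocarbonylation (titanacyclopentene plus CO) on 16. The C1 epimers can then be equilibrated through the dienolate (DBU).
2. Step 7 (crotylboration): the Felkin and anti selectivities may not both be high, which would give a wrong C10 diastereomer. Fallback: change the C10 source to (S)-Roche ester by adding its derived (R)-2-methylbut-3-enyl Grignard to the corresponding C8 aldehyde. C8 would then be corrected by Mitsunobu esterification with angelic acid.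
3. Step 9 (Barton–McCombie on a hindered secondary thionocarbonate): the C9 radical may cyclise 5-exo-dig onto the alkyne. Fallback: ionic deoxygenation of 13 via its mesylate with LiEt3BH, which has no radical intermediate.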